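## Retrosynthetic overview
1. Gentiside G ⇒ ester C(acyl)–O bond, made last. The partners are unprotected 2,3-dihydroxybenzoic acid and the C20 anteiso chain kept at the acid oxidation level, (S)-17-methylnonadecanoic acid. They are joined by a reductive, boron-templated cross-esterification.
2. (S)-17-Methylnonadecanoic acid ⇒ C15–C16 sp3–sp3 bond: 15-bromopentadecanoic acid plus (S)-2-methylbutyl Grignard. The only stereocentre is bought from the chiral pool.
3. 15-Bromopentadecanoic acid ⇒ ω-pentadecalactone + HBr.
4. Rings: none is built. The arene is purchased, the 16-membered lactone is opened in step 1, and the transient boron chelate rings of the last step are lost at work-up.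

Assumption: the SMILES is read as sixteen CH2 groups between the ester oxygen and the stereocentre, so the target is (S)-17-methylnonadecyl 2,3-dihydroxybenzoate (C27H46O4), and commercial (S)-(+)-1-bromo-2-methylbutane is used at its catalogue optical purity.

## Route

Step 1
Reactants: 1 ω-pentadecalactone (oxacyclohexadecan-2-one)
Product: 2 15-bromopentadecanoic acid
Conditions: 33% HBr/AcOH, cat. H2SO4, 100 °C (sealed), 16 h; pour into H2O; recrystallise (hexane)
Reagents that add atoms: hydrogen bromide, Br
Why: Acid-mediated alkyl–oxygen cleavage of an ester (SN2 attack of bromide on the O–CH2 carbon of the protonated lactone) opens the macrolide irreversibly and differentiates the two chain ends in one operation; no stereocentre is involved.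

Step 2
Reactants: 2 15-bromopentadecanoic acid, 3 (S)-(+)-1-bromo-2-methylbutane
Product: 6 (S)-17-methylnonadecanoic acid, via (S)-2-methylbutylmagnesium bromide 4 (not isolated), via chloromagnesium 15-bromopentadecanoate 5 (not isolated)
Conditions: 3, Mg, THF, 40 °C (gives 4, 1.5 equiv); separately 2, MeMgCl (1.0 equiv), THF, −20 °C (gives 5); add 4, Li2CuCl4 (3 mol %), NMP (4 equiv), −20 °C → rt; 1 M HCl
Reagents that add atoms: none
Why: Kochi-type copper-catalysed sp3–sp3 Grignard cross-coupling, in which the cuprate from 4 displaces the primary bromide of 5 while the pre-formed magnesium carboxylate is inert to RMgX, and the (S) stereocentre comes unchanged from chiral-pool 3 because it is β to the C–Mg bond and takes part in no bond change.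

Step 3
Reactants: 6 (S)-17-methylnonadecanoic acid, 7 2,3-dihydroxybenzoic acid
Product: 11 gentiside G [(S)-17-methylnonadecyl 2,3-dihydroxybenzoate], via tris(alkoxy)boroxine 8 (not isolated), via salicylate-mode acyloxyborate chelate 9 (not isolated), via catecholborate-masked ester 10 (not isolated)
Conditions: BH3·SMe2 (1.1 equiv), THF, 0 °C → rt, 3 h; strip volatiles in vacuo; 7 (1.0 equiv), PhMe, reflux, Dean–Stark/4 Å MS, Ar, 16–24 h; 1 M HCl/EtOAc
Reagents that add atoms: none
Why: Proposed new method: a boron-relay reductive cross-esterification of two different carboxylic acids, in which the boron left by the standard BH3 reduction of aliphatic acid 6 (alkoxyboroxine 8, one B per alkoxy group, no B–H left after evacuation) is re-used as a 1:1 template; the salicylate unit of 7 (CO2H plus 2-OH) condenses on the RO–B unit with loss of water to the six-membered chelate 9, a boron mixed anhydride whose activated acyl carbon takes up the boron-bound (or transiently released) primary alkoxide, and the step is driven forward because boron then slips to the very stable five-membered catecholborate 10, which also shields the catechol from O-acylation and oxidation until acidic work-up frees 11; the closest known reaction types are boric-acid-catalysed chemoselective esterification of α-hydroxy acids through chelated acyloxyborates, boron-mediated direct amidation, and the RCO2CH2R by-product of under-stoichiometric borane reductions; no stereocentre is formed and C17 is remote and untouched.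

## Compound list
1 | ω-pentadecalactone (oxacyclohexadecan-2-one) | O=C1CCCCCCCCCCCCCCO1 | starting material
2 | 15-bromopentadecanoic acid | OC(=O)CCCCCCCCCCCCCCBr | intermediate
3 | (S)-(+)-1-bromo-2-methylbutane | CC[C@H](C)CBr | starting material
4 | (S)-2-methylbutylmagnesium bromide | CC[C@H](C)C[Mg]Br | intermediate
5 | chloromagnesium 15-bromopentadecanoate | Cl[Mg]OC(=O)CCCCCCCCCCCCCCBr | intermediate
6 | (S)-17-methylnonadecanoic acid | CC[C@H](C)CCCCCCCCCCCCCCCC(=O)O | intermediate
7 | 2,3-dihydroxybenzoic acid | OC(=O)c1cccc(O)c1O | starting material
8 | 2,4,6-tris[(S)-17-methylnonadecyloxy]boroxine | CC[C@H](C)CCCCCCCCCCCCCCCCOB1OB(OCCCCCCCCCCCCCCCC[C@@H](C)CC)OB(OCCCCCCCCCCCCCCCC[C@@H](C)CC)O1 | intermediate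
9 | 8-hydroxy-2-[(S)-17-methylnonadecyloxy]-4H-1,3,2-benzodioxaborinin-4-one | CC[C@H](C)CCCCCCCCCCCCCCCCOB1OC(=O)c2cccc(O)c2O1 | intermediate
10 | (S)-17-methylnonadecyl 2-hydroxy-1,3,2-benzodioxaborole-4-carboxylate | CC[C@H](C)CCCCCCCCCCCCCCCCOC(=O)c1cccc2OB(O)Oc12 | intermediate
11 | gentiside G, (S)-17-methylnonadecyl 2,3-dihydroxybenzoate | CC[C@H](C)CCCCCCCCCCCCCCCCOC(=O)c1cccc(O)c1O | target

## Step count and risks
Total step count: 3. Longest linear sequence: 3 (1 → 2 → 6 → 11).

**Step 3 (the proposed new step, highest risk).**
- Boron may rest on the catechol oxygens of 7 instead of the salicylate site, which would make acyl transfer slow.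
- 7 dissolves poorly in toluene.
- Some aryl ester (depside) may form.
- The fallback uses known chemistry and forms the alkyl C–O bond instead of the acyl C–O bond. It sets out from 8 in the same flask and comes back at 11.
- Quenching 8 with MeOH/H2O liberates (S)-17-methylnonadecan-1-ol F5.
- F5 is then coupled with unprotected 7 under Mitsunobu conditions (PPh3, DIAD, THF, 0 °C → rt). Only the carboxylic acid (pKa about 3) competes effectively as pronucleophile, so the carboxylate displaces the alkoxyphosphonium by SN2 and the phenols stay free.

**Step 2 (medium risk).**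
- The carboxylate slurry and the β-branched Grignard can make the coupling sluggish.
- Reduction or elimination by-products (C15 acids) are hard to remove from 6.
- The fallback replaces the catalytic coupling by stabilised-carbanion alkylation and reductive desulfonylation. It sets out from 3 and 2 and comes back at 6.
- PhSO2Na (cat. NaI, DMF, 90 °C) converts 3 into (S)-2-methylbutyl phenyl sulfone F3.
- n-BuLi (2.1 equiv in total, the first equivalent consumed by the acid proton of 2; THF/DMPU, −78 °C → rt) metalates F3 next to sulfur. Alkylation with 2 then gives (17S)-17-methyl-16-(phenylsulfonyl)nonadecanoic acid F4. It forms as irrelevant C16 epimers, and C17 is not acidic.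
- Na(Hg)/Na2HPO4/MeOH removes the sulfonyl group to give 6.

**Step 1 (lowest risk).**
- Opening may be incomplete, or oligoester may form under the strong-acid conditions.
- The fallback separates acyl cleavage from a neutral bromination. It sets out from 1 and comes back at 2.
- Catalytic NaOMe in refluxing MeOH transesterifies 1 to methyl 15-hydroxypentadecanoate F1.
- Appel bromination (CBr4, PPh3, CH2Cl2, 0 °C) gives methyl 15-bromopentadecanoate F2.
- LiOH (THF/H2O, rt) followed by acidification gives 2.

## Further compounds
F1 | step 1 | methyl 15-hydroxypentadecanoate | COC(=O)CCCCCCCCCCCCCCO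
F2 | step 1 | methyl 15-bromopentadecanoate | COC(=O)CCCCCCCCCCCCCCBr
F3 | step 2 | (S)-2-methylbutyl phenyl sulfone | CC[C@H](C)CS(=O)(=O)c1ccccc1
F4 | step 2 | (17S)-17-methyl-16-(phenylsulfonyl)nonadecanoic acid (C16 epimers) | CC[C@H](C)C(CCCCCCCCCCCCCCC(=O)O)S(=O)(=O)c1ccccc1
F5 | step 3 | (S)-17-methylnonadecan-1-ol | CC[C@H](C)CCCCCCCCCCCCCCCCO
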